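All runs are calculated for an exercise; noise was put on by code.

Read the loss of target from the balance gap, not from the fall of target.

| flask | substrate | reagent | free catalyst | remark | time |
|---|---|---|---|---|---|
| violet | 0.024 M | 0.055 M | 2.5 mM | run made earlier |  |
| grey | 0.13 M | 0.055 M | 2.5 mM | run made earlier |  |
| west | 0.020 M | 0.0550 M | 2.5 mM |  | 1.0 h |
| south-west | 0.030 M | 0.0550 M | 2.5 mM |  | 1.0 h |
| north | 0.050 M | 0.0550 M | 2.5 mM |  | 1.0 h |
| south-east | 0.080 M | 0.0550 M | 2.5 mM |  | 1.0 h |

| run | time / min | target / % | substrate / % |
|---|---|---|---|
| violet | 4.00 | 16.2 | 82.7 |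
| violet | 10.0 | 16.0 | 80.5 |
| violet | 20.0 | 13.4 | 76.8 |
| violet | 30.0 | 12.2 | 74.4 |
| grey | 4.00 | 10.2 | 81.9 |
| grey | 10.0 | 8.4 | 73.8 |
| grey | 20.0 | 6.2 | 67.1 |
| grey | 30.0 | 3.0 | 62.3 |

(scatter of a reading: 0.5 percentage points)

- [target] at the end for west, south-west, north, south-east, in this order
- the shape of the row from first to last (falls all the way / falls, then rises / rises, then falls / hardly changes / rises all the way)

- "hardly changes" means that all values lie within two and a half points (for a concentration: within two and a half percent of the largest)

1. The balance gap is the part of the charge found neither as substrate nor as target. From the first reading to the last it grows by 12.3 % in violet and by 26.8 % in grey. Conversion of substrate into target leaves this gap unchanged.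

2. Assume that each loss event removes one substrate and one target, so the gap grows by two units per event. Dividing the growth by twice the mean [substrate] times mean [target] and the elapsed time gives 0.884 L mol⁻¹ min⁻¹ in violet and 0.833 L mol⁻¹ min⁻¹ in grey. Their mean is the loss constant 0.858 L mol⁻¹ min⁻¹, the second-order constant of target loss as read from the gap. One over the loss constant times [substrate] is the lifetime of target.

3. The second way uses the logarithmic fall of target divided by mean [substrate]. It gives 0.579 L mol⁻¹ min⁻¹ in violet and 0.502 L mol⁻¹ min⁻¹ in grey, less than the gap values. This way is the one that cheats. Half the gap growth exceeds the fall of target by 2.1 percentage points in violet and 6.2 points in grey, so target was still being fed while it fell.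

4. An unfed reckoning, my own, starts from violet's first target share and applies the loss constant with a mean substrate share of 75.3 %. Its row peaks at 0.0276 M, with 1.57 mM, 1.64 mM, 1.33 mM and 0.716 mM. The feed comes on top of this row; as read from the two runs it was 0.516 mM in violet and 8.06 mM in grey, more at the higher charge.

5. The forecast differs from this reckoning: 0.0021 M, 0.0024 M, 0.0024 M, 0.0019 M, rises, then falls, on the ground that “Target therefore relaxes towards a floor”.

6. The flasks give 0.00188 M, 0.00216 M, 0.00221 M, 0.00180 M, rises, then falls, turning at 0.041 M.

    substrate + reagent + free catalyst ⇌ free catalyst + target (K = 3.75 L mol⁻¹, k = 31.5 L² mol⁻² s⁻¹)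
    substrate + target → side product (k = 0.0142 L mol⁻¹ s⁻¹)
    free catalyst → spent catalyst (k = 0.00206 s⁻¹)

At the end of west, target is made at 0.0280 of the rate at which it is used up, each step taken net, with free catalyst at 0.0602 % of its charge, and the loss constant gives target a lifetime of 82.5 min there. In south-east the same lifetime at the end is shorter, 24.9 min, and target stands at 2.24 % of the substrate charged.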